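**Plan**
1. Cuts, in retrosynthetic order: O5–Si; O1–C8a of the pyran (aryl bromide plus tertiary alcohol); C3=C4 back to an alkyne; C4–C4a (aryl iodide plus terminal alkyne); the propargylic carbinol back to an epoxy chloride and an (E)-allylic alcohol; the cyclohexene into a diene and a 2-substituted acrolein.
2. Forward: the cyclohexene ring is made first by Diels–Alder reaction and its side arm is grown to the tertiary propargylic alcohol; the separately built bromo-iodo arene is attached, the alkyne is semihydrogenated, and the 2H-pyran ring is closed last.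
3. Stereochemistry: ring C1/C2 come from a catalyst-controlled endo Diels–Alder reaction whose endo formyl group (cis to the C2 methyl) is later reduced to the C1 methyl; methacrolein as dienophile would give the C1 epimer. Chromene C2 comes from Sharpless epoxidation and is never touched again.
4. Enabling feature: the tertiary allylic aryl ether O1–C2 would ionise if the pyran were closed at C2, but the ring can instead be closed at O1–C8a on the benzene ring, with the (Z)-C3=C4 alkene holding the C2 hydroxyl beside C8a.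

Key step: step 16

Assumption: the (S)-prolinol-derived oxazaborolidinium catalyst is taken to expose the enal face that leads to (1S,2R)-4, in line with its usual facial preference for 2-substituted acroleins; the antipodal catalyst is equally accessible if the sense is the reverse.
Remark: cyclohexene locants 1–3 follow the target side chain throughout. From 4 onward the ring keeps one spatial arrangement (C1 methyl, or its formyl precursor, cis to the C2 methyl); the CIP letters differ between 4, 6 and 7 only because substituent priorities change.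

**Step 1**
Reactants: 1 hex-5-enal
Product: 2 2-methylidenehex-5-enal
Conditions: 37% aq. CH2O, pyrrolidine (10 mol %), propionic acid (10 mol %), i-PrOH, 45 °C
Reagents that add atoms: formaldehyde, C=O
Why: Organocatalytic Mannich condensation (α-methylenation of an aldehyde through its enamine, then loss of the amine) should convert the α-CH2 into the 1,1-disubstituted enal without touching the remote alkene.

**Step 2**
Reactants: 2 2-methylidenehex-5-enal; 3 (E)-3-methylpenta-1,3-diene
Product: 4 (1S,2R)-1-(but-3-en-1-yl)-2,3-dimethylcyclohex-3-ene-1-carbaldehyde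
Conditions: (S)-α,α-diphenylprolinol-derived B-(o-tolyl)oxazaborolidine·Tf2NH (20 mol %), diene (3 equiv), CH2Cl2, −78 → −40 °C
Reagents that add atoms: none
Why: In this enantioselective Lewis acid-catalysed Diels–Alder reaction of a 2-substituted acrolein the unsubstituted diene terminus should bond to the enal β-carbon ("ortho" orientation), the activated formyl group should sit endo and so end cis to the C2 methyl, and the chiral boron cation should select the enal face, which sets C1 and C2 together.

**Step 3**
Reactants: 4 (1S,2R)-1-(but-3-en-1-yl)-2,3-dimethylcyclohex-3-ene-1-carbaldehyde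
Product: 6 (1R,2S)-1-(but-3-en-1-yl)-1,2,3-trimethylcyclohex-3-ene, via aldehyde hydrazone 5 (not isolated)
Conditions: N2H4·H2O, KOH, diethylene glycol, argon, 130 °C then 200 °C
Reagents that add atoms: none
Why: Wolff–Kishner reduction (Huang-Minlon modification) of the non-enolisable neopentyl aldehyde should turn the formyl group into the C1 methyl cis to the C2 methyl, with air excluded so that no diimide forms to reduce the terminal alkene.

**Step 4**
Reactants: 6 (1R,2S)-1-(but-3-en-1-yl)-1,2,3-trimethylcyclohex-3-ene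
Product: 7 4-[(1S,2S)-1,2,3-trimethylcyclohex-3-en-1-yl]butan-2-one
Conditions: PdCl2 (10 mol %), CuCl (1 equiv), O2 (1 atm), DMF/H2O, rt
Reagents that add atoms: water, O
Why: Tsuji–Wacker oxidation should be selective for the monosubstituted alkene (Markovnikov hydroxypalladation), the trisubstituted ring alkene being inert under these conditions.

**Step 5**
Reactants: 7 4-[(1S,2S)-1,2,3-trimethylcyclohex-3-en-1-yl]butan-2-one; 8 triethyl phosphonoacetate
Product: 9 ethyl (2E)-3-methyl-5-[(1S,2S)-1,2,3-trimethylcyclohex-3-en-1-yl]pent-2-enoate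
Conditions: NaH, THF, 0 °C → reflux; minor (Z)-isomer removed by chromatography
Reagents that add atoms: none
Why: Horner–Wadsworth–Emmons olefination of a methyl ketone is expected to favour the (E)-enoate, in which the larger chain lies trans to the ester.

**Step 6**
Reactants: 9 ethyl (2E)-3-methyl-5-[(1S,2S)-1,2,3-trimethylcyclohex-3-en-1-yl]pent-2-enoate
Product: 10 (2E)-3-methyl-5-[(1S,2S)-1,2,3-trimethylcyclohex-3-en-1-yl]pent-2-en-1-ol
Conditions: i-Bu2AlH (2.5 equiv), CH2Cl2, −78 °C
Reagents that add atoms: none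
Why: 1,2-Reduction of the enoate with diisobutylaluminium hydride should give the allylic alcohol without conjugate reduction or loss of alkene geometry.

**Step 7**
Reactants: 10 (2E)-3-methyl-5-[(1S,2S)-1,2,3-trimethylcyclohex-3-en-1-yl]pent-2-en-1-ol
Product: 11 [(2R,3R)-3-methyl-3-{2-[(1S,2S)-1,2,3-trimethylcyclohex-3-en-1-yl]ethyl}oxiran-2-yl]methanol
Conditions: Ti(OiPr)4 (10 mol %), D-(−)-diethyl tartrate (12 mol %), t-BuOOH, 4 Å molecular sieves, CH2Cl2, −20 °C
Reagents that add atoms: tert-butyl hydroperoxide, CC(C)(C)OO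
Why: Sharpless asymmetric epoxidation with the D-(−)-tartrate complex should deliver oxygen to the face of the (E)-allylic alcohol that gives the (2R,3R)-epoxide, which fixes the future chromene C2 under reagent control while the ring alkene, lacking a directing hydroxyl, stays untouched.

**Step 8**
Reactants: 11 [(2R,3R)-3-methyl-3-{2-[(1S,2S)-1,2,3-trimethylcyclohex-3-en-1-yl]ethyl}oxiran-2-yl]methanol
Product: 12 (2R,3S)-3-(chloromethyl)-2-methyl-2-{2-[(1S,2S)-1,2,3-trimethylcyclohex-3-en-1-yl]ethyl}oxirane
Conditions: PPh3, CCl4, NaHCO3, reflux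
Reagents that add atoms: carbon tetrachloride, ClC(Cl)(Cl)Cl
Why: Appel chlorination should replace the primary hydroxyl by SN2 attack of chloride on the alkoxyphosphonium ion, leaving the epoxide and both of its stereocentres intact under the buffered conditions.

**Step 9**
Reactants: 12 (2R,3S)-3-(chloromethyl)-2-methyl-2-{2-[(1S,2S)-1,2,3-trimethylcyclohex-3-en-1-yl]ethyl}oxirane
Product: 14 (3R)-3-methyl-5-[(1S,2S)-1,2,3-trimethylcyclohex-3-en-1-yl]pent-1-yn-3-ol, via chloroalkenyl carbinol 13 (not isolated)
Conditions: n-BuLi (3.3 equiv), THF, −40 → −20 °C; aq. NH4Cl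
Reagents that add atoms: none
Why: Base-induced double elimination of a 2,3-epoxy chloride should open the epoxide by β-elimination at the CH–O bond and then expel HCl to give the acetylide, so the quaternary C–O bond and its configuration are never broken.

**Step 10**
Reactants: 15 2,3,4-trimethoxybenzaldehyde
Product: 16 5-bromo-2,3,4-trimethoxybenzaldehyde
Conditions: NBS, MeCN, rt
Reagents that add atoms: N-bromosuccinimide, O=C1CCC(=O)N1Br
Why: Electrophilic aromatic bromination should go to C5, the only free position that is ortho and para to methoxy groups and meta to the formyl group.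

**Step 11**
Reactants: 16 5-bromo-2,3,4-trimethoxybenzaldehyde
Product: 18 5-bromo-2,3,4-trimethoxyphenol, via aryl formate 17 (not isolated)
Conditions: mCPBA, CH2Cl2, rt; then K2CO3, MeOH, rt
Reagents that add atoms: 3-chloroperoxybenzoic acid, OOC(=O)c1cccc(Cl)c1
Why: Baeyer–Villiger oxidation of the electron-rich benzaldehyde should proceed with aryl migration to the formate, which methanolysis converts into the phenol.

**Step 12**
Reactants: 18 5-bromo-2,3,4-trimethoxyphenol
Product: 19 3-bromo-2-iodo-4,5,6-trimethoxyphenol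
Conditions: NIS, TsOH (cat.), MeCN, 0 °C
Reagents that add atoms: N-iodosuccinimide, O=C1CCC(=O)N1I
Why: Electrophilic aromatic iodination can only occur at the single remaining ring C–H, which is ortho to the activating hydroxyl.

**Step 13**
Reactants: 19 3-bromo-2-iodo-4,5,6-trimethoxyphenol
Product: 20 (3-bromo-2-iodo-4,5,6-trimethoxyphenoxy)triisopropylsilane
Conditions: TIPSOTf, 2,6-lutidine, CH2Cl2, 0 °C → rt
Reagents that add atoms: triisopropylsilyl trifluoromethanesulfonate, CC(C)[Si](OS(=O)(=O)C(F)(F)F)(C(C)C)C(C)C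
Why: O-Silylation with the reactive silyl triflate should protect the hindered phenol as a bulky ether that withstands amine, carbonate and hydrogenation conditions and is too crowded to migrate to a neighbouring alkoxide.

**Step 14**
Reactants: 20 (3-bromo-2-iodo-4,5,6-trimethoxyphenoxy)triisopropylsilane; 14 (3R)-3-methyl-5-[(1S,2S)-1,2,3-trimethylcyclohex-3-en-1-yl]pent-1-yn-3-ol
Product: 21 (3R)-1-{2-bromo-3,4,5-trimethoxy-6-[(triisopropylsilyl)oxy]phenyl}-3-methyl-5-[(1S,2S)-1,2,3-trimethylcyclohex-3-en-1-yl]pent-1-yn-3-ol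
Conditions: PdCl2(PPh3)2 (5 mol %), CuI (10 mol %), Et3N/THF (degassed), 50 °C
Reagents that add atoms: none
Why: In this Sonogashira coupling oxidative addition at the C–I bond is much faster than at C–Br, so only the iodide should be replaced, and free tertiary propargylic alcohols are standard alkyne partners.

**Step 15**
Reactants: 21 (3R)-1-{2-bromo-3,4,5-trimethoxy-6-[(triisopropylsilyl)oxy]phenyl}-3-methyl-5-[(1S,2S)-1,2,3-trimethylcyclohex-3-en-1-yl]pent-1-yn-3-ol
Product: 22 (1Z,3R)-1-{2-bromo-3,4,5-trimethoxy-6-[(triisopropylsilyl)oxy]phenyl}-3-methyl-5-[(1S,2S)-1,2,3-trimethylcyclohex-3-en-1-yl]pent-1-en-3-ol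
Conditions: H2 (1 atm), Pd/CaCO3 poisoned with Pb(OAc)2, quinoline, EtOAc, rt
Reagents that add atoms: none
Why: Heterogeneous syn-semihydrogenation of the alkyne on the poisoned catalyst should stop at the (Z)-alkene and leave the aryl bromide and the trisubstituted ring alkene alone.

**Step 16**
Reactants: 22 (1Z,3R)-1-{2-bromo-3,4,5-trimethoxy-6-[(triisopropylsilyl)oxy]phenyl}-3-methyl-5-[(1S,2S)-1,2,3-trimethylcyclohex-3-en-1-yl]pent-1-en-3-ol
Product: 23 triisopropyl({(2R)-6,7,8-trimethoxy-2-methyl-2-{2-[(1S,2S)-1,2,3-trimethylcyclohex-3-en-1-yl]ethyl}-2H-chromen-5-yl}oxy)silane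
Conditions: Pd(OAc)2 (5 mol %), 2-di-tert-butylphosphino-2′,4′,6′-triisopropylbiphenyl (10 mol %), Cs2CO3 (2 equiv), toluene, 80 °C
Reagents that add atoms: none
Why: Zerovalent palladium, formed in the flask from Pd(OAc)2 and the phosphine, should insert into the C8a–Br bond, the tertiary hydroxyl then binds and is deprotonated by Cs2CO3 to a seven-membered aryl(alkoxo)palladium chelate, and C–O reductive elimination forms O1–C8a. The closest known reaction type is the palladium-catalysed intramolecular aryl etherification (Buchwald–Hartwig C–O coupling) of tertiary alcohols to oxygen heterocycles. The 2H-pyran ring closes by heteroatom–aryl bond formation at an sp2 carbon through that reductive elimination, not by substitution at C2, so C2 keeps all four bonds, no new stereocentre arises and the (R) configuration from step 7 passes on unchanged. The step needs reductive elimination to outrun protodebromination and β-carbon scission: the tertiary alkoxide has no carbinol hydrogen for β-hydride elimination, the (Z)-C3=C4 alkene holds the oxygen next to palladium, and the bulky electron-rich phosphine speeds both insertion into the hindered, electron-rich bromide and the C–O elimination. The silyl ether at O5 keeps the arene from becoming a phenoxide.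

**Step 17**
Reactants: 23 triisopropyl({(2R)-6,7,8-trimethoxy-2-methyl-2-{2-[(1S,2S)-1,2,3-trimethylcyclohex-3-en-1-yl]ethyl}-2H-chromen-5-yl}oxy)silane
Product: 24 (2R)-6,7,8-trimethoxy-2-methyl-2-{2-[(1S,2S)-1,2,3-trimethylcyclohex-3-en-1-yl]ethyl}-2H-chromen-5-ol
Conditions: n-Bu4NF, AcOH, THF (degassed), 0 °C
Reagents that add atoms: none
Why: Fluoride-induced desilylation of the aryl silyl ether, buffered with acetic acid, should free the C5 phenol without exposing the acid-labile chromene or the oxidation-prone phenoxide to harsh conditions.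

**Compound list**
1 | hex-5-enal | C=CCCCC=O | starting material
2 | 2-methylidenehex-5-enal | C=CCCC(=C)C=O | intermediate
3 | (E)-3-methylpenta-1,3-diene | C/C=C(C)/C=C | starting material
4 | (1S,2R)-1-(but-3-en-1-yl)-2,3-dimethylcyclohex-3-ene-1-carbaldehyde (formyl cis to C2 methyl) | C=CCC[C@]1(C=O)CCC=C(C)[C@H]1C | intermediate
5 | hydrazone of 4 | C=CCC[C@]1(C=NN)CCC=C(C)[C@H]1C | intermediate (not isolated)
6 | (1R,2S)-1-(but-3-en-1-yl)-1,2,3-trimethylcyclohex-3-ene (C1 and C2 methyls cis) | C=CCC[C@]1(C)CCC=C(C)[C@H]1C | intermediate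
7 | 4-[(1S,2S)-1,2,3-trimethylcyclohex-3-en-1-yl]butan-2-one | CC(=O)CC[C@]1(C)CCC=C(C)[C@H]1C | intermediate
8 | triethyl phosphonoacetate | CCOC(=O)CP(=O)(OCC)OCC | starting material
9 | ethyl (2E)-3-methyl-5-[(1S,2S)-1,2,3-trimethylcyclohex-3-en-1-yl]pent-2-enoate | CCOC(=O)/C=C(\C)CC[C@]1(C)CCC=C(C)[C@H]1C | intermediate
10 | (2E)-3-methyl-5-[(1S,2S)-1,2,3-trimethylcyclohex-3-en-1-yl]pent-2-en-1-ol | OC/C=C(\C)CC[C@]1(C)CCC=C(C)[C@H]1C | intermediate
11 | [(2R,3R)-3-methyl-3-{2-[(1S,2S)-1,2,3-trimethylcyclohex-3-en-1-yl]ethyl}oxiran-2-yl]methanol | OC[C@H]1O[C@]1(C)CC[C@]2(C)CCC=C(C)[C@H]2C | intermediate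
12 | (2R,3S)-3-(chloromethyl)-2-methyl-2-{2-[(1S,2S)-1,2,3-trimethylcyclohex-3-en-1-yl]ethyl}oxirane | ClC[C@H]1O[C@]1(C)CC[C@]2(C)CCC=C(C)[C@H]2C | intermediate
13 | (3R)-1-chloro-3-methyl-5-[(1S,2S)-1,2,3-trimethylcyclohex-3-en-1-yl]pent-1-en-3-ol (present as its lithium alkoxide, alkene geometry undefined) | ClC=C[C@](C)(O)CC[C@]1(C)CCC=C(C)[C@H]1C | intermediate (not isolated)
14 | (3R)-3-methyl-5-[(1S,2S)-1,2,3-trimethylcyclohex-3-en-1-yl]pent-1-yn-3-ol | C#C[C@](C)(O)CC[C@]1(C)CCC=C(C)[C@H]1C | intermediate
15 | 2,3,4-trimethoxybenzaldehyde | COc1ccc(C=O)c(OC)c1OC | starting material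
16 | 5-bromo-2,3,4-trimethoxybenzaldehyde | COc1c(Br)cc(C=O)c(OC)c1OC | intermediate
17 | 5-bromo-2,3,4-trimethoxyphenyl formate | COc1c(Br)cc(OC=O)c(OC)c1OC | intermediate (not isolated)
18 | 5-bromo-2,3,4-trimethoxyphenol | COc1c(Br)cc(O)c(OC)c1OC | intermediate
19 | 3-bromo-2-iodo-4,5,6-trimethoxyphenol | COc1c(O)c(I)c(Br)c(OC)c1OC | intermediate
20 | (3-bromo-2-iodo-4,5,6-trimethoxyphenoxy)triisopropylsilane | COc1c(O[Si](C(C)C)(C(C)C)C(C)C)c(I)c(Br)c(OC)c1OC | intermediate
21 | (3R)-1-{2-bromo-3,4,5-trimethoxy-6-[(triisopropylsilyl)oxy]phenyl}-3-methyl-5-[(1S,2S)-1,2,3-trimethylcyclohex-3-en-1-yl]pent-1-yn-3-ol | COc1c(O[Si](C(C)C)(C(C)C)C(C)C)c(C#C[C@](C)(O)CC[C@]2(C)CCC=C(C)[C@H]2C)c(Br)c(OC)c1OC | intermediate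
22 | (1Z,3R)-1-{2-bromo-3,4,5-trimethoxy-6-[(triisopropylsilyl)oxy]phenyl}-3-methyl-5-[(1S,2S)-1,2,3-trimethylcyclohex-3-en-1-yl]pent-1-en-3-ol | COc1c(O[Si](C(C)C)(C(C)C)C(C)C)c(/C=C\[C@](C)(O)CC[C@]2(C)CCC=C(C)[C@H]2C)c(Br)c(OC)c1OC | intermediate
23 | triisopropyl({(2R)-6,7,8-trimethoxy-2-methyl-2-{2-[(1S,2S)-1,2,3-trimethylcyclohex-3-en-1-yl]ethyl}-2H-chromen-5-yl}oxy)silane | COc1c(O[Si](C(C)C)(C(C)C)C(C)C)c2c(c(OC)c1OC)O[C@](C)(CC[C@]1(C)CCC=C(C)[C@H]1C)C=C2 | intermediate
24 | (2R)-6,7,8-trimethoxy-2-methyl-2-{2-[(1S,2S)-1,2,3-trimethylcyclohex-3-en-1-yl]ethyl}-2H-chromen-5-ol | COc1c(O)c2c(c(OC)c1OC)O[C@](C)(CC[C@]1(C)CCC=C(C)[C@H]1C)C=C2 | target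

**Totals**
Total step count: 17. Longest linear sequence: 13 steps (steps 1–9 and 14–17, from hex-5-enal); the arene branch (steps 10–13) joins at step 14.

**Steps most likely to fail**

Step 16. Insertion of zerovalent palladium into the di-ortho-substituted, electron-rich C8a–Br bond may lag behind catalyst decay, and the allylic palladium alkoxide may be diverted into protodebromination or β-carbon scission. The fallback sets out from 22. Diimide (2-nitrobenzenesulfonyl hydrazide, Et3N) reduces only the disubstituted styrenyl alkene and gives the saturated bromo alcohol F1. Its flexible, non-allylic tertiary alkoxide is closed onto C8a by copper-catalysed Ullmann etherification (CuI, 3,4,7,8-tetramethyl-1,10-phenanthroline, Cs2CO3, toluene, 110 °C), which does not depend on palladium insertion, to give the chroman silyl ether F2. Benzylic dehydrogenation with DDQ (dioxane, reflux) then installs C3=C4 and comes back to the route at 23. The bond formed is still O1–C8a and C2 is still untouched.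

Step 2. Endo/exo or regiochemical discrimination may be poor at the congested C1–C2 bond, or facial selectivity may erode with the trisubstituted diene terminus. The fallback sets out from 3. A Diels–Alder reaction with methyl acrylate (the same oxazaborolidine activated by AlBr3, enantiomer chosen for the series shown) should give the cis ester methyl (1S,2S)-2,3-dimethylcyclohex-3-ene-1-carboxylate F3. Its enolate (lithium diisopropylamide, THF/DMPU, −78 °C) is alkylated with 4-iodobut-1-ene from the face anti to the C2 methyl, which sets C1 by substrate control and gives the quaternary ester F4. LiAlH4 reduces it to the neopentyl alcohol F5, and oxidation with 1,1,1-triacetoxy-1,1-dihydro-1,2-benziodoxol-3(1H)-one comes back to the route at 4.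

Step 15. The hydrogenation may stall at the doubly hindered alkyne, over-reduce, or cause hydrodebromination. The fallback sets out from 14 and 20, bypasses steps 14 and 15, and builds the (Z)-alkene by coupling instead of reduction. Iodination of 14 (NIS, cat. AgNO3, acetone) gives the iodoalkyne F6, and diimide syn-reduction (2-nitrobenzenesulfonyl hydrazide, Et3N) gives the (Z)-iodoalkene F7. Iodine–magnesium exchange on 20 (i-PrMgCl·LiCl, THF, −40 °C) gives the arylmagnesium chloride F8, which ZnCl2 converts into the arylzinc chloride F9. Negishi coupling of F9 with F7 (Pd(PPh3)4, THF, 40 °C) proceeds with retention of alkene geometry and comes back to the route at 22.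

**Further compounds**
F1 | step 16 | (3R)-1-{2-bromo-3,4,5-trimethoxy-6-[(triisopropylsilyl)oxy]phenyl}-3-methyl-5-[(1S,2S)-1,2,3-trimethylcyclohex-3-en-1-yl]pentan-3-ol | COc1c(O[Si](C(C)C)(C(C)C)C(C)C)c(CC[C@](C)(O)CC[C@]2(C)CCC=C(C)[C@H]2C)c(Br)c(OC)c1OC
F2 | step 16 | triisopropyl({(2R)-6,7,8-trimethoxy-2-methyl-2-{2-[(1S,2S)-1,2,3-trimethylcyclohex-3-en-1-yl]ethyl}-3,4-dihydro-2H-chromen-5-yl}oxy)silane | COc1c(O[Si](C(C)C)(C(C)C)C(C)C)c2c(c(OC)c1OC)O[C@](C)(CC[C@]1(C)CCC=C(C)[C@H]1C)CC2
F3 | step 2 | methyl (1S,2S)-2,3-dimethylcyclohex-3-ene-1-carboxylate | COC(=O)[C@H]1CCC=C(C)[C@H]1C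
F4 | step 2 | methyl (1S,2R)-1-(but-3-en-1-yl)-2,3-dimethylcyclohex-3-ene-1-carboxylate | C=CCC[C@]1(C(=O)OC)CCC=C(C)[C@H]1C
F5 | step 2 | [(1S,2R)-1-(but-3-en-1-yl)-2,3-dimethylcyclohex-3-en-1-yl]methanol | C=CCC[C@]1(CO)CCC=C(C)[C@H]1C
F6 | step 15 | (3R)-1-iodo-3-methyl-5-[(1S,2S)-1,2,3-trimethylcyclohex-3-en-1-yl]pent-1-yn-3-ol | IC#C[C@](C)(O)CC[C@]1(C)CCC=C(C)[C@H]1C
F7 | step 15 | (1Z,3R)-1-iodo-3-methyl-5-[(1S,2S)-1,2,3-trimethylcyclohex-3-en-1-yl]pent-1-en-3-ol | I/C=C\[C@](C)(O)CC[C@]1(C)CCC=C(C)[C@H]1C
F8 | step 15 | {2-bromo-3,4,5-trimethoxy-6-[(triisopropylsilyl)oxy]phenyl}magnesium chloride | COc1c(O[Si](C(C)C)(C(C)C)C(C)C)c([Mg]Cl)c(Br)c(OC)c1OC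
F9 | step 15 | {2-bromo-3,4,5-trimethoxy-6-[(triisopropylsilyl)oxy]phenyl}zinc chloride | COc1c(O[Si](C(C)C)(C(C)C)C(C)C)c([Zn]Cl)c(Br)c(OC)c1OC
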